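**Retrosynthetic overview**
1. The target comes from its C50 methyl ester by ester reduction. The ester comes from two Wittig olefinations (C11=C12, then C11′=C12′) of the C10 trienedial with a ring-A and a ring-B C20 phosphonium salt.
2. Each salt comes from a 2-substituted α-ionone (vinyl Grignard, then Ph3P·HBr). Both side chains are grown by cross-metathesis from one common 2-allyl handle.
3. Rings A and B are formed first, in two parallel flasks, before any polyene exists. Each closure copies the carotenoid cyclase: proton-initiated C1–C6 closure of an acyclic isopropenyl dienone, loss of H4 to the ε-alkene, and transfer of chirality from C2 to C6 (the 5E dienone gives cis ring A, the 5Z dienone gives trans ring B).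
4. Both dienones come from (R)-limonene. Ring ozonolysis delivers the C2 stereocentre, the isopropenyl group, the C5 methyl ketone and the side-chain aldehyde in one step; methylenation, ethynylation and a Saucy–Marbet extension follow, and the 5E/5Z pair is separated.

Assumption: ring atoms carry carotenoid numbers (C1 gem-dimethyl, C2 side-chain carbon, C5 methyl-bearing alkene carbon, C6 polyene-bearing carbon). The target SMILES is read as (2S,6R,2′R,6′S): ring A (prenyl) is cis-2,6, ring B (hydroxyprenyl) is trans-2,6, and C2 and C2′ have the same spatial arrangement.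

**Route**

Step 1
Reactants: 1 (R)-(+)-limonene; 2 ozone
Product: 4 (3R)-6-oxo-3-(prop-1-en-2-yl)heptanal, via ozonide 3 (not isolated)
Conditions: O3 (1.0 equiv, titrated), CH2Cl2, −78 °C; then Me2S, −78 °C → rt
Reagents that add atoms: ozone, [O-][O+]=O
Why: Ozonolysis with reductive work-up; electrophilic ozone attacks the trisubstituted ring alkene much faster than the 1,1-disubstituted isopropenyl group, and the limonene stereocentre is untouched and becomes C2 of both rings.

Step 2
Reactants: 4 (3R)-6-oxo-3-(prop-1-en-2-yl)heptanal; 5 methyltriphenylphosphonium bromide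
Product: 7 (5R)-5-(prop-1-en-2-yl)oct-7-en-2-one, via methylenetriphenylphosphorane 6 (not isolated)
Conditions: Ph3PCH3Br (1.0 equiv), KN(SiMe3)2 (0.98 equiv), THF, 0 °C; then 4, −78 → 0 °C
Reagents that add atoms: methyltriphenylphosphonium bromide, C[P+](c1ccccc1)(c1ccccc1)c1ccccc1.[Br-]
Why: Wittig methylenation; the unstabilised ylide reacts with the aldehyde far faster than with the methyl ketone at low temperature, giving an acid-inert allyl handle, and the stereocentre is β to the aldehyde so it cannot epimerise.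

Step 3
Reactants: 7 (5R)-5-(prop-1-en-2-yl)oct-7-en-2-one; 8 ethynylmagnesium bromide
Product: 9 (3RS,6R)-3-methyl-6-(prop-1-en-2-yl)non-8-en-1-yn-3-ol
Conditions: HC≡CMgBr (1.5 equiv), THF, 0 °C; aq. NH4Cl
Reagents that add atoms: ethynylmagnesium bromide, C#C[Mg]Br
Why: Grignard 1,2-addition to the methyl ketone gives the tertiary propargylic alcohol; the new carbinol centre is destroyed in step 4, so both epimers are carried on.

Step 4
Reactants: 9 (3RS,6R)-3-methyl-6-(prop-1-en-2-yl)non-8-en-1-yn-3-ol; 10 2-methoxypropene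
Product: 13 (3E,5E,9R)-6-methyl-9-(prop-1-en-2-yl)dodeca-3,5,11-trien-2-one and 14 (3E,5Z,9R)-6-methyl-9-(prop-1-en-2-yl)dodeca-3,5,11-trien-2-one (ratio about 3:2; separated), via propargyl isopropenyl ether 11 (not isolated), via allenyl ketone 12 (not isolated)
Conditions: CH2=C(OMe)CH3 (4 equiv), p-MeC6H4SO3H·H2O (0.1 mol %), sealed vessel, 90 °C, 10 h; then NaOH (0.1 equiv), MeOH/H2O, 0 °C → rt; chromatography on SiO2 (hexane/Et2O), mixed fractions recycled
Reagents that add atoms: 2-methoxypropene, COC(C)=C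
Why: Saucy–Marbet reaction; acid-catalysed isopropenyl transfer, propargyl Claisen rearrangement and base isomerisation of the allenyl ketone give the pseudoionone-type 3E-dienone as a 5E/5Z pair that separates like the pseudoionone isomers, the trace acid does not touch the isopropenyl group or its neighbouring stereocentre, and the two geometric isomers are wanted in nearly the ratio in which they form.

Step 5
Reactants: 13 (3E,5E,9R)-6-methyl-9-(prop-1-en-2-yl)dodeca-3,5,11-trien-2-one
Product: 15 (2S,6R)-2-allyl-α-ionone, (3E)-4-[(1R,5S)-2,6,6-trimethyl-5-(prop-2-en-1-yl)cyclohex-2-en-1-yl]but-3-en-2-one (cis)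
Conditions: 85% H3PO4, toluene, 15–20 °C, vigorous stirring, ca. 1 h; aq. NaHCO3; chromatography on AgNO3-impregnated SiO2
Reagents that add atoms: none
Why: Proposed new method: a cation–olefin cyclisation that copies the cyclase step of C50-carotenoid biosynthesis, in which Markovnikov protonation of the isopropenyl C1=C16 bond (the monosubstituted allyl group and the electron-poor dienone are far less basic) gives the C1 cation, the 5E alkene closes the C1–C6 bond through a chair with the C2 allyl group and the C6 enone chain both equatorial, and loss of H4 gives the ε-alkene, so the limonene-derived C2 centre sets C6 as R (cis); in that chair the C2–H bond is gauche to the vacant orbital and the C2–allyl bond is anti to the incoming C6, which disfavours hydride shift or proton loss at C2, and the closest known reactions are the H3PO4 cyclisations of pseudoionone to α-ionone and of pseudoirones to cis- and trans-α-irone.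

Step 6
Reactants: 14 (3E,5Z,9R)-6-methyl-9-(prop-1-en-2-yl)dodeca-3,5,11-trien-2-one
Product: 16 (2S,6S)-2-allyl-α-ionone, (3E)-4-[(1S,5S)-2,6,6-trimethyl-5-(prop-2-en-1-yl)cyclohex-2-en-1-yl]but-3-en-2-one (trans)
Conditions: 85% H3PO4, toluene, 15–20 °C, vigorous stirring, ca. 2 h; aq. NaHCO3; chromatography on AgNO3-impregnated SiO2
Reagents that add atoms: none
Why: Proposed new method: the same biomimetic cation–olefin cyclisation run on the 5Z isomer, in which the C1 cation formed by Markovnikov protonation of the isopropenyl group is captured by the 5Z alkene through the chair that keeps the C2 allyl group equatorial and therefore places the C6 enone chain axial (the substituent cis to C4 on the alkene becomes axial, which also avoids allylic strain with the C5 methyl), and loss of H4 gives the ε-alkene with C6 as S (trans); the closest known reactions are the H3PO4 cyclisations of pseudoionone to α-ionone and of pseudoirones to cis- and trans-α-irone.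

Step 7
Reactants: 15 (2S,6R)-2-allyl-α-ionone; 17 2-methyl-2-butene
Product: 18 (2S,6R)-2-prenyl-α-ionone, (3E)-4-[(1R,5S)-2,6,6-trimethyl-5-(3-methylbut-2-en-1-yl)cyclohex-2-en-1-yl]but-3-en-2-one
Conditions: second-generation Grubbs catalyst RuCl2(=CHPh)(PCy3)(H2IMes) (3 mol %), 1,4-benzoquinone (10 mol %), 2-methyl-2-butene/CH2Cl2, 40 °C
Reagents that add atoms: 2-methyl-2-butene, CC=C(C)C
Why: Olefin cross-metathesis converts the terminal allyl group into prenyl; the ring trisubstituted alkene and the hindered, electron-poor enone alkene do not take part, and no stereocentre is touched.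

Step 8
Reactants: 18 (2S,6R)-2-prenyl-α-ionone; 19 vinylmagnesium bromide
Product: 20 (1E,3RS)-3-methyl-1-[(1R,5S)-2,6,6-trimethyl-5-(3-methylbut-2-en-1-yl)cyclohex-2-en-1-yl]penta-1,4-dien-3-ol
Conditions: CH2=CHMgBr (1.3 equiv), THF, −30 → 0 °C; aq. NH4Cl
Reagents that add atoms: vinylmagnesium bromide, C=C[Mg]Br
Why: Grignard 1,2-addition to the enone carbonyl gives the tertiary bis-allylic carbinol; C6 is not deprotonated under these conditions and the new carbinol centre disappears in step 9.

Step 9
Reactants: 20 tertiary carbinol; 21 triphenylphosphine hydrobromide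
Product: 22 [(2E,4E)-3-methyl-5-[(1R,5S)-2,6,6-trimethyl-5-(3-methylbut-2-en-1-yl)cyclohex-2-en-1-yl]penta-2,4-dien-1-yl]triphenylphosphonium bromide (ring-A C20 salt)
Conditions: Ph3P·HBr (1.05 equiv), MeOH, 20 °C, 16 h, dark; crystallisation
Reagents that add atoms: triphenylphosphine hydrobromide, [Br-].[PH+](c1ccccc1)(c1ccccc1)c1ccccc1
Why: Allylic transposition (SN1′); the tertiary bis-allylic alcohol ionises to a pentadienyl cation that PPh3 captures at the primary terminus to give the 7E,9E salt, as in the standard C15 Wittig-salt preparation from vinyl-ionols, while the isolated prenyl and ring alkenes are not protonated and C6 keeps its configuration.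

Step 10
Reactants: 16 (2S,6S)-2-allyl-α-ionone; 23 methyl methacrylate
Product: 24 (2R,6S)-2-[(2E)-3-(methoxycarbonyl)but-2-en-1-yl]-α-ionone, methyl (2E)-2-methyl-4-[(1R,5S)-4,6,6-trimethyl-5-[(1E)-3-oxobut-1-en-1-yl]cyclohex-3-en-1-yl]but-2-enoate
Conditions: second-generation Hoveyda–Grubbs catalyst RuCl2(=CH-C6H4-2-O-i-Pr)(H2IMes) (5 mol %), methyl methacrylate (10 equiv), 1,4-benzoquinone (10 mol %), CH2Cl2, 40 °C
Reagents that add atoms: methyl methacrylate, C=C(C)C(=O)OC
Why: Olefin cross-metathesis of the terminal allyl group with the 1,1-disubstituted acrylate gives the trisubstituted enoate under thermodynamic control (E, ring CH2 trans to CO2Me), which is the hydroxyprenyl group at the ester oxidation level; the C2 descriptor changes from S to R only because the priorities change.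

Step 11
Reactants: 24 ester-bearing α-ionone; 19 vinylmagnesium bromide
Product: 25 methyl (2E)-4-[(1R,5S)-5-[(1E,3RS)-3-hydroxy-3-methylpenta-1,4-dien-1-yl]-4,6,6-trimethylcyclohex-3-en-1-yl]-2-methylbut-2-enoate
Conditions: CH2=CHMgBr (1.15 equiv), THF, −78 → −40 °C; aq. NH4Cl
Reagents that add atoms: vinylmagnesium bromide, C=C[Mg]Br
Why: Chemoselective Grignard 1,2-addition; at −78 °C the methyl ketone reacts much faster than the α-methyl-branched conjugated ester.

Step 12
Reactants: 25 tertiary carbinol; 21 triphenylphosphine hydrobromide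
Product: 26 [(2E,4E)-5-[(1S,5R)-5-[(2E)-4-methoxy-3-methyl-4-oxobut-2-en-1-yl]-2,6,6-trimethylcyclohex-2-en-1-yl]-3-methylpenta-2,4-dien-1-yl]triphenylphosphonium bromide (ring-B C20 salt)
Conditions: Ph3P·HBr (1.05 equiv), MeOH, 20 °C, 16 h, dark; crystallisation
Reagents that add atoms: triphenylphosphine hydrobromide, [Br-].[PH+](c1ccccc1)(c1ccccc1)c1ccccc1
Why: Same allylic transposition (SN1′) as in step 9; the methyl ester is inert in methanolic HBr·PPh3 and the ring stereocentres are untouched.

Step 13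
Reactants: 22 ring-A C20 salt; 27 (2E,4E,6E)-2,7-dimethylocta-2,4,6-trienedial
Product: 29 (2E,4E,6E,8E,10E,12E)-2,7,11-trimethyl-13-[(1R,5S)-2,6,6-trimethyl-5-(3-methylbut-2-en-1-yl)cyclohex-2-en-1-yl]trideca-2,4,6,8,10,12-hexaenal, via ring-A ylide 28 (not isolated)
Conditions: 27 (3 equiv), NaOMe (1.1 equiv), CH2Cl2/MeOH, 0 °C → rt, argon, dark; then reflux in heptane (Z → E); excess 27 recovered
Reagents that add atoms: (2E,4E,6E)-2,7-dimethylocta-2,4,6-trienedial, O=C/C(C)=C/C=C/C=C(C)/C=O
Why: Wittig olefination of one formyl group of the excess symmetric dialdehyde forms C11=C12; the 11E/11Z mixture is brought to all-E by thermal isomerisation, and the ring stereocentres are remote from the ylide.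

Step 14
Reactants: 29 C30 apo-aldehyde; 26 ring-B C20 salt
Product: 31 (2S,6R,2′R,6′S)-2-(3-methylbut-2-en-1-yl)-2′-[(2E)-3-(methoxycarbonyl)but-2-en-1-yl]-ε,ε-carotene, via ring-B ylide 30 (not isolated)
Conditions: NaOMe (1.2 equiv), CH2Cl2/MeOH, 0 °C → rt, argon, dark; then reflux in heptane (Z → E); crystallisation
Reagents that add atoms: none
Why: A second Wittig olefination forms C11′=C12′ and completes the C50 skeleton; the methyl ester is indifferent to NaOMe/MeOH, and heating plus crystallisation give the all-E polyene.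

Step 15
Reactants: 31 C50 methyl ester
Product: 32 CNP0304855.1, (2S,6R,2′R,6′S)-2-(3-methylbut-2-en-1-yl)-2′-[(2E)-4-hydroxy-3-methylbut-2-en-1-yl]-ε,ε-carotene
Conditions: i-Bu2AlH (3 equiv), CH2Cl2, −78 °C, argon, dark; aq. potassium sodium tartrate
Reagents that add atoms: none
Why: Hydride 1,2-reduction of the isolated enoate by i-Bu2AlH gives the primary (E)-allylic alcohol and leaves the hydrocarbon polyene and all stereocentres unchanged.

**Compound list**

1 | (R)-(+)-limonene | CC1=CC[C@@H](CC1)C(C)=C | starting material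
2 | ozone | [O-][O+]=O | starting material
3 | ozonide of the ring alkene of 1 (7,8,9-trioxabicyclo[4.2.1]nonane, not isolated) | CC12OOC(O1)C[C@@H](CC2)C(C)=C | intermediate
4 | (3R)-6-oxo-3-(prop-1-en-2-yl)heptanal | O=CC[C@@H](CCC(C)=O)C(C)=C | intermediate
5 | methyltriphenylphosphonium bromide | C[P+](c1ccccc1)(c1ccccc1)c1ccccc1.[Br-] | starting material
6 | methylenetriphenylphosphorane (not isolated) | C=P(c1ccccc1)(c1ccccc1)c1ccccc1 | intermediate
7 | (5R)-5-(prop-1-en-2-yl)oct-7-en-2-one | C=CC[C@@H](CCC(C)=O)C(C)=C | intermediate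
8 | ethynylmagnesium bromide | C#C[Mg]Br | starting material
9 | (3RS,6R)-3-methyl-6-(prop-1-en-2-yl)non-8-en-1-yn-3-ol | C=CC[C@@H](CCC(C)(O)C#C)C(C)=C | intermediate
10 | 2-methoxypropene | COC(C)=C | starting material
11 | (6R)-3-methyl-3-(prop-1-en-2-yloxy)-6-(prop-1-en-2-yl)non-8-en-1-yne (not isolated) | C=CC[C@@H](CCC(C)(OC(C)=C)C#C)C(C)=C | intermediate
12 | (9R)-6-methyl-9-(prop-1-en-2-yl)dodeca-4,5,11-trien-2-one (not isolated) | C=CC[C@@H](CCC(C)=C=CCC(C)=O)C(C)=C | intermediate
13 | (3E,5E,9R)-6-methyl-9-(prop-1-en-2-yl)dodeca-3,5,11-trien-2-one | C=CC[C@@H](CC/C(C)=C/C=C/C(C)=O)C(C)=C | intermediate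
14 | (3E,5Z,9R)-6-methyl-9-(prop-1-en-2-yl)dodeca-3,5,11-trien-2-one | C=CC[C@@H](CC/C(C)=C\C=C\C(C)=O)C(C)=C | intermediate
15 | (2S,6R)-2-allyl-α-ionone (cis) | C=CC[C@H]1CC=C(C)[C@@H](/C=C/C(C)=O)C1(C)C | intermediate
16 | (2S,6S)-2-allyl-α-ionone (trans) | CC(=O)/C=C/[C@H]1C(C)=CC[C@H](CC=C)C1(C)C | intermediate
17 | 2-methyl-2-butene | CC=C(C)C | starting material
18 | (2S,6R)-2-(3-methylbut-2-en-1-yl)-α-ionone | CC(C)=CC[C@H]1CC=C(C)[C@@H](/C=C/C(C)=O)C1(C)C | intermediate
19 | vinylmagnesium bromide | C=C[Mg]Br | starting material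
20 | (1E,3RS)-3-methyl-1-[(1R,5S)-2,6,6-trimethyl-5-(3-methylbut-2-en-1-yl)cyclohex-2-en-1-yl]penta-1,4-dien-3-ol | CC(C)=CC[C@H]1CC=C(C)[C@@H](/C=C/C(C)(O)C=C)C1(C)C | intermediate
21 | triphenylphosphine hydrobromide | [Br-].[PH+](c1ccccc1)(c1ccccc1)c1ccccc1 | starting material
22 | ring-A C20 phosphonium bromide (7E,9E) | CC(C)=CC[C@H]1CC=C(C)[C@@H](/C=C/C(C)=C/C[P+](c2ccccc2)(c2ccccc2)c2ccccc2)C1(C)C.[Br-] | intermediate
23 | methyl methacrylate | C=C(C)C(=O)OC | starting material
24 | (2R,6S)-2-[(2E)-3-(methoxycarbonyl)but-2-en-1-yl]-α-ionone | CC(=O)/C=C/[C@H]1C(C)=CC[C@H](C/C=C(\C)C(=O)OC)C1(C)C | intermediate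
25 | methyl (2E)-4-[(1R,5S)-5-[(1E,3RS)-3-hydroxy-3-methylpenta-1,4-dien-1-yl]-4,6,6-trimethylcyclohex-3-en-1-yl]-2-methylbut-2-enoate | C=CC(C)(O)/C=C/[C@H]1C(C)=CC[C@H](C/C=C(\C)C(=O)OC)C1(C)C | intermediate
26 | ring-B C20 phosphonium bromide (7′E,9′E) | c1ccccc1[P+](c1ccccc1)(c1ccccc1)C/C=C(C)/C=C/[C@H]2C(C)=CC[C@H](C/C=C(\C)C(=O)OC)C2(C)C.[Br-] | intermediate
27 | (2E,4E,6E)-2,7-dimethylocta-2,4,6-trienedial | O=C/C(C)=C/C=C/C=C(C)/C=O | starting material
28 | ring-A ylide from 22 (not isolated) | CC(C)=CC[C@H]1CC=C(C)[C@@H](/C=C/C(C)=C/C=P(c2ccccc2)(c2ccccc2)c2ccccc2)C1(C)C | intermediate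
29 | (2E,4E,6E,8E,10E,12E)-2,7,11-trimethyl-13-[(1R,5S)-2,6,6-trimethyl-5-(3-methylbut-2-en-1-yl)cyclohex-2-en-1-yl]trideca-2,4,6,8,10,12-hexaenal | CC(C)=CC[C@H]1CC=C(C)[C@@H](/C=C/C(C)=C/C=C/C(C)=C/C=C/C=C(C)/C=O)C1(C)C | intermediate
30 | ring-B ylide from 26 (not isolated) | c1ccccc1P(c1ccccc1)(c1ccccc1)=C/C=C(C)/C=C/[C@H]2C(C)=CC[C@H](C/C=C(\C)C(=O)OC)C2(C)C | intermediate
31 | (2S,6R,2′R,6′S)-2-(3-methylbut-2-en-1-yl)-2′-[(2E)-3-(methoxycarbonyl)but-2-en-1-yl]-ε,ε-carotene | CC(C)=CC[C@H]1CC=C(C)[C@@H](/C=C/C(C)=C/C=C/C(C)=C/C=C/C=C(C)/C=C/C=C(C)/C=C/[C@H]2C(C)=CC[C@H](C/C=C(\C)C(=O)OC)C2(C)C)C1(C)C | intermediate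
32 | CNP0304855.1, (2S,6R,2′R,6′S)-2-(3-methylbut-2-en-1-yl)-2′-[(2E)-4-hydroxy-3-methylbut-2-en-1-yl]-ε,ε-carotene | CC(C)=CC[C@H]1CC=C(C)[C@@H](/C=C/C(C)=C/C=C/C(C)=C/C=C/C=C(C)/C=C/C=C(C)/C=C/[C@H]2C(C)=CC[C@H](C/C=C(\C)CO)C2(C)C)C1(C)C | target

**Step count and risks**

Total: 15 steps (4 shared, 4 for each C20 salt including its ring closure, 3 for assembly). Longest linear sequence: 11 steps (1–5, 7–9, 13–15).

The first risk is step 5. The C1 cation sits next to the C2–H bond, so the C2 configuration can leak if the cation returns to the tetrasubstituted C1=C2 alkene or suffers a C2→C1 hydride shift before ring closure; mixtures of ring-alkene isomers are also possible. The fallback replaces chirality transfer by resolution; it sets out from 15 of reduced stereochemical purity and comes back to 15. NaBH4/CeCl3·7H2O (MeOH, 0 °C) gives (2S,6R,9RS)-2-allyl-α-ionol F1. Lipase from Burkholderia cepacia with vinyl acetate (t-BuOMe, 30 °C) acetylates only 9R carbinols, giving (2S,6R,9R)-2-allyl-α-ionyl acetate F2. Any ring-enantiomeric material gives the diastereomeric (2R,6S,9R)-2-allyl-α-ionyl acetate F3, which is removed by chromatography. K2CO3/MeOH then gives (2S,6R,9R)-2-allyl-α-ionol F4, and MnO2 (CH2Cl2) returns stereochemically pure 15.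

The second risk is step 6. The 5Z geometry must survive until the C1–C6 bond forms and the enone chain must go axial. If the protonated dienone equilibrates to 5E first, the flask gives mainly cis 15 (which is not lost, since it joins the ring-A line) and too little trans 16. The fallback sets the trans relationship thermodynamically and not through alkene geometry; it sets out from 15 and comes back at 16, and it makes no compound that the compound list does not hold (F0). KOH (5% in MeOH, 20 °C) epimerises C6, the γ-position of the enone, towards the more stable trans isomer in which the enone chain is pseudo-axial and free of strain with the C5 methyl, as base does with cis-α-irone. The reaction is stopped before the ring alkene moves into conjugation; 16 is separated on AgNO3-impregnated SiO2 and recovered 15 is recycled. C2 is not touched, so this also supplies ring B from resolved 15 if step 5 needed its fallback.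

The third risk is step 10. Cross-metathesis with a 1,1-disubstituted acrylate next to an enone may be slow, give E/Z mixtures, or isomerise allyl to propenyl. The fallback installs the ester side chain by Wittig olefination before the ring is closed, since a conjugated ester is as inert to H3PO4 as the allyl group; it sets out from 4 and comes back at 24. Methyl 2-(triphenylphosphoranylidene)propanoate (CH2Cl2, rt; aldehyde-selective, E) gives methyl (2E,5R)-2-methyl-8-oxo-5-(prop-1-en-2-yl)non-2-enoate F5. HC≡CMgBr (THF, −40 °C) gives methyl (2E,5R)-8-hydroxy-2,8-dimethyl-5-(prop-1-en-2-yl)dec-2-en-9-ynoate F6. 2-Methoxypropene with acid, then NaOH as in step 4, passes through methyl (2E,5R)-2,8-dimethyl-8-(prop-1-en-2-yloxy)-5-(prop-1-en-2-yl)dec-2-en-9-ynoate F7 and methyl (2E,5R)-2,8-dimethyl-12-oxo-5-(prop-1-en-2-yl)trideca-2,8,9-trienoate F8 to methyl (2E,5R,8Z,10E)-2,8-dimethyl-12-oxo-5-(prop-1-en-2-yl)trideca-2,8,10-trienoate F9, formed together with its 8E isomer methyl (2E,5R,8E,10E)-2,8-dimethyl-12-oxo-5-(prop-1-en-2-yl)trideca-2,8,10-trienoate F10, which is removed by chromatography. 85% H3PO4 as in step 6 converts F9 into 24.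

**Further compounds**

F1 | step 5 | (2S,6R,9RS)-2-allyl-α-ionol | C=CC[C@H]1CC=C(C)[C@@H](/C=C/C(C)O)C1(C)C
F2 | step 5 | (2S,6R,9R)-2-allyl-α-ionyl acetate | C=CC[C@H]1CC=C(C)[C@@H](/C=C/[C@@H](C)OC(C)=O)C1(C)C
F3 | step 5 | (2R,6S,9R)-2-allyl-α-ionyl acetate | C=CC[C@@H]1CC=C(C)[C@H](/C=C/[C@@H](C)OC(C)=O)C1(C)C
F4 | step 5 | (2S,6R,9R)-2-allyl-α-ionol | C=CC[C@H]1CC=C(C)[C@@H](/C=C/[C@@H](C)O)C1(C)C
F0 | step 6 | none | none
F5 | step 10 | methyl (2E,5R)-2-methyl-8-oxo-5-(prop-1-en-2-yl)non-2-enoate | COC(=O)/C(C)=C/C[C@@H](CCC(C)=O)C(C)=C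
F6 | step 10 | methyl (2E,5R)-8-hydroxy-2,8-dimethyl-5-(prop-1-en-2-yl)dec-2-en-9-ynoate | COC(=O)/C(C)=C/C[C@@H](CCC(C)(O)C#C)C(C)=C
F7 | step 10 | methyl (2E,5R)-2,8-dimethyl-8-(prop-1-en-2-yloxy)-5-(prop-1-en-2-yl)dec-2-en-9-ynoate | COC(=O)/C(C)=C/C[C@@H](CCC(C)(OC(C)=C)C#C)C(C)=C
F8 | step 10 | methyl (2E,5R)-2,8-dimethyl-12-oxo-5-(prop-1-en-2-yl)trideca-2,8,9-trienoate | COC(=O)/C(C)=C/C[C@@H](CCC(C)=C=CCC(C)=O)C(C)=C
F9 | step 10 | methyl (2E,5R,8Z,10E)-2,8-dimethyl-12-oxo-5-(prop-1-en-2-yl)trideca-2,8,10-trienoate | COC(=O)/C(C)=C/C[C@@H](CC/C(C)=C\C=C\C(C)=O)C(C)=C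
F10 | step 10 | methyl (2E,5R,8E,10E)-2,8-dimethyl-12-oxo-5-(prop-1-en-2-yl)trideca-2,8,10-trienoate | COC(=O)/C(C)=C/C[C@@H](CC/C(C)=C/C=C/C(C)=O)C(C)=C
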